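**Direct plan and its weak points**

A direct plan would O-alkylate 3,5-dibromo-2-methoxyphenol A1 to the aryloxyacetone A2 and build the second benzene ring on it by a [3+3] double aldol condensation with sodium nitromalonaldehyde A3, which would give the nitrophenol A4. It would then mesylate the phenol, reduce the nitro group to the aniline A5, brominate ortho to the amino group, remove the amino group through the diazonium salt and cleave the mesylate.
- The ring-forming condensation of A2 with A3 would be weak: a slow double aldol in aqueous base on an unsymmetrical, base-sensitive α-aryloxy ketone with a shock-sensitive salt, placed in the middle of the sequence.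
- The five operations after it (mesylation, nitro reduction, bromination, deamination, demesylation) would form one C–Br bond and build nothing of the skeleton; the nitrogen would be brought in only to be removed.
- The length would be a weakness in itself: about nine linear steps from A1, with the finished diaryl ether exposed late to bromination of an electron-rich aniline and to a diazonium reduction.

**Retrosynthetic overview of the new route**

- Ring A (the 3,5-dibromo-2-methoxyphenoxy ring) is not taken as an arene. Its C1–O bond to the bridging oxygen is cut back to an SN2 opening of 2,3-epoxycyclohexanone at the α-carbon by the phenoxide of ring B, and its C2 oxygen (the later OMe) is the ketone oxygen.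
- The 2-aryloxycyclohexenone is then dehydrogenated to the phenol. The new free OH at C2 of ring A directs both bromines to C3 and C5 (ortho and para to it) and is methylated afterwards.
- Ring B is aromatic throughout: 2-(benzyloxy)phenol is brominated para to its free OH, and that OH becomes the bridging oxygen. Ring A is carried as a saturated ring and aromatised only after the ether bond exists.
- This avoids the nitromalonaldehyde ring synthesis and the nitro/amino/diazonium detour. Every bromine is placed by the oxygen director already in the molecule, and the only protecting group is one benzyl ether.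

Key step: step 2

Remark: 2,3-epoxycyclohexanone (7-oxabicyclo[4.1.0]heptan-2-one) is taken as a catalogue compound and used as the racemate; its two stereocentres are destroyed in step 2, and the target is achiral.

**Route**

Step 1
Reactants: 1 2-(benzyloxy)phenol
Product: 2 2-(benzyloxy)-4-bromophenol
Conditions: NBS (1.0 equiv), MeCN, −20 → 0 °C, dark
Reagents that add atoms: N-bromosuccinimide, O=C1CCC(=O)N1Br
Why: Electrophilic aromatic bromination in which the free hydroxyl group outranks the benzyloxy group as director and its para position is open, as in the bromination of guaiacol to 4-bromoguaiacol, so the bromine of ring B is set para to the oxygen that becomes the bridge.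

Step 2
Reactants: 2 2-(benzyloxy)-4-bromophenol; 3 2,3-epoxycyclohexanone (7-oxabicyclo[4.1.0]heptan-2-one, racemic)
Product: 5 2-[2-(benzyloxy)-4-bromophenoxy]cyclohex-2-en-1-one, via trans-β-hydroxy ketone 4 (not isolated)
Conditions: KH (0.2 equiv), 18-crown-6 (0.2 equiv), 3 (1.3 equiv), THF, 0 → 65 °C
Reagents that add atoms: none
Why: The potassium phenoxide of 2 opens the epoxide of 3 by SN2 attack at C2, the carbon next to the carbonyl group, whose π* orbital lowers the barrier of the displacement; this is the reaction type by which thiolates, azide and phenoxides turn 2,3-epoxycyclohexanone into 2-hetero-substituted cyclohex-2-enones. The alkoxide of the trans-hydroxy ketone 4 is protonated by the next molecule of 2, so base is needed only in catalytic amount, and E1cB loss of water through the C2 enolate drives the reversible opening to the conjugated enol ether 5. No ring is closed, and the two stereocentres of 4 (set trans by inversion at C2) vanish on dehydration, so neither strain nor stereocontrol enters. The selectivity needed is attack at C2 and not at C3, secured by the carbonyl activation of C2 and by the fact that an adduct at C3 would expel the phenoxide again by E1cB at the cost of some 3, which is used in excess, together with O- and not C-alkylation of the phenoxide, secured by the crown-ether-separated potassium ion pair. The step makes the diaryl ether C–O bond at an sp3 carbon with no metal catalyst and no aryl halide partner, so the aryl bromide of 2 is a spectator, and it places the bridging oxygen and the carbonyl oxygen of the future ring A in the vicinal relation of the target.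

Step 3
Reactants: 5 2-[2-(benzyloxy)-4-bromophenoxy]cyclohex-2-en-1-one
Product: 7 2-[2-(benzyloxy)-4-bromophenoxy]phenol, via cyclohexa-2,5-dienone 6 (not isolated)
Conditions: LiN(SiMe3)2 (1.1 equiv), THF, −78 °C; PhS(Cl)=NtBu (1.2 equiv), −78 °C → rt; aq NH4Cl
Reagents that add atoms: none
Why: Mukaiyama dehydrogenation, in which kinetic deprotonation at C6 gives the cross-conjugated lithium enolate, its carbon attacks the sulfur of N-tert-butylbenzenesulfinimidoyl chloride, and syn-elimination of the sulfenamide through a five-membered transition state gives dienone 6, a keto tautomer of the phenol that aromatises at once, with no reagent present that touches the aryl bromide or the benzyl ether.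

Step 4
Reactants: 7 2-[2-(benzyloxy)-4-bromophenoxy]phenol
Product: 8 2-[2-(benzyloxy)-4-bromophenoxy]-4,6-dibromophenol
Conditions: NBS (2.05 equiv), MeCN, −10 °C → rt, dark
Reagents that add atoms: N-bromosuccinimide, O=C1CCC(=O)N1Br
Why: Electrophilic aromatic bromination directed by the new free hydroxyl group of ring A to its open para and ortho positions, which are C5 and C3 of ring A in the target, while the benzyloxy ring, an aryl ether already deactivated by its bromine, should react far more slowly with two equivalents of reagent.

Step 5
Reactants: 8 2-[2-(benzyloxy)-4-bromophenoxy]-4,6-dibromophenol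
Product: 9 2-(benzyloxy)-4-bromo-1-(3,5-dibromo-2-methoxyphenoxy)benzene
Conditions: MeI (1.5 equiv), K2CO3 (2 equiv), DMF, rt
Reagents that add atoms: iodomethane, CI
Why: Williamson O-methylation (SN2 on MeI) of the only acidic group, the hindered but strongly acidic dibromophenol, whose phenoxide forms completely with carbonate in DMF.

Step 6
Reactants: 9 2-(benzyloxy)-4-bromo-1-(3,5-dibromo-2-methoxyphenoxy)benzene
Product: 10 5-bromo-2-(3,5-dibromo-2-methoxyphenoxy)phenol (target)
Conditions: BCl3 (2.5 equiv), C6HMe5 (3 equiv), CH2Cl2, −78 °C; then H2O
Reagents that add atoms: none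
Why: Lewis acid-mediated cleavage of the aryl benzyl ether, in which BCl3 ionises the O–CH2Ph bond at −78 °C and pentamethylbenzene traps the benzyl cation by Friedel–Crafts alkylation, a reagent pair known to leave aryl methyl ethers and aryl bromides intact, whereas hydrogenolysis would endanger the three C–Br bonds.

**Compound list**

1 | 2-(benzyloxy)phenol | Oc1ccccc1OCc1ccccc1 | starting material
2 | 2-(benzyloxy)-4-bromophenol | Oc1ccc(Br)cc1OCc1ccccc1 | intermediate
3 | 2,3-epoxycyclohexanone (7-oxabicyclo[4.1.0]heptan-2-one; racemic, one enantiomer drawn) | O=C1CCC[C@H]2O[C@@H]12 | starting material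
4 | trans-2-[2-(benzyloxy)-4-bromophenoxy]-3-hydroxycyclohexan-1-one (racemic, one enantiomer drawn) | O=C1CCC[C@@H](O)[C@@H]1Oc1ccc(Br)cc1OCc1ccccc1 | intermediate
5 | 2-[2-(benzyloxy)-4-bromophenoxy]cyclohex-2-en-1-one | O=C1CCCC=C1Oc1ccc(Br)cc1OCc1ccccc1 | intermediate
6 | 2-[2-(benzyloxy)-4-bromophenoxy]cyclohexa-2,5-dien-1-one | O=C1C=CCC=C1Oc1ccc(Br)cc1OCc1ccccc1 | intermediate
7 | 2-[2-(benzyloxy)-4-bromophenoxy]phenol | Oc1ccccc1Oc1ccc(Br)cc1OCc1ccccc1 | intermediate
8 | 2-[2-(benzyloxy)-4-bromophenoxy]-4,6-dibromophenol | Oc1c(Br)cc(Br)cc1Oc1ccc(Br)cc1OCc1ccccc1 | intermediate
9 | 2-(benzyloxy)-4-bromo-1-(3,5-dibromo-2-methoxyphenoxy)benzene | COc1c(Br)cc(Br)cc1Oc1ccc(Br)cc1OCc1ccccc1 | intermediate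
10 | 5-bromo-2-(3,5-dibromo-2-methoxyphenoxy)phenol (achiral) | COc1c(Br)cc(Br)cc1Oc1ccc(Br)cc1O | target

**Step count and risks**

Total steps: 6. Longest linear sequence: 6 (steps 1 to 6; compound 3 is bought).

Steps most likely to fail:

1. Step 2. Base-induced isomerisation and self-condensation of the epoxy ketone could outrun the opening by the hindered phenoxide, or the dehydration could stall at the hydroxy ketone. The fallback sets out from 2 and comes back at 7. Nucleophilic aromatic substitution of the phenoxide of 2 on 2-fluorobenzaldehyde (K2CO3, DMF, 110 °C) would give 2-[2-(benzyloxy)-4-bromophenoxy]benzaldehyde F1. Baeyer–Villiger oxidation with mCPBA in CH2Cl2 would give 2-[2-(benzyloxy)-4-bromophenoxy]phenyl formate F2, and NaOH in MeOH/H2O would free phenol 7. This gives up the saturated-ring construction of ring A but keeps the hydroxyl-directed bromination of steps 4 to 6.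

2. Step 3. Proton exchange between the enolate and its sulfur adduct, or deprotonation at the γ-carbon, could leave the dehydrogenation incomplete, and the phenoxide formed could be sulfenylated by excess reagent. The fallback sets out from 5 and comes back at 7. It works from the acid side by halogenation and dehydrohalogenation: CuBr2 (2.2 equiv) and LiBr in MeCN at reflux would brominate C6 through the copper-bound enol to give 6-bromo-2-[2-(benzyloxy)-4-bromophenoxy]cyclohex-2-en-1-one F3, which would lose HBr under the same conditions and tautomerise to 7.

3. Step 6. Chelation of BCl3 between the methoxy oxygen and the bridging oxygen could lead to partial loss of the methyl ether during debenzylation. The fallback sets out from 8 and comes back at 10. It reverses the order and relies on acidity in place of protection: debenzylation of 8 (BCl3, C6HMe5, CH2Cl2, −78 °C), where no methyl ether is present, would give 4,6-dibromo-2-(4-bromo-2-hydroxyphenoxy)phenol F4. MeI (1.0 equiv) with K2CO3 (1.0 equiv) in acetone at rt would then methylate mainly the markedly more acidic dibromophenol oxygen of ring A, which alone is ionised by one equivalent of base, and give 10.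

**Further compounds**

F1 | step 2 | 2-[2-(benzyloxy)-4-bromophenoxy]benzaldehyde | O=Cc1ccccc1Oc1ccc(Br)cc1OCc1ccccc1
F2 | step 2 | 2-[2-(benzyloxy)-4-bromophenoxy]phenyl formate | O=COc1ccccc1Oc1ccc(Br)cc1OCc1ccccc1
F3 | step 3 | 6-bromo-2-[2-(benzyloxy)-4-bromophenoxy]cyclohex-2-en-1-one (racemic) | O=C1C(Br)CCC=C1Oc1ccc(Br)cc1OCc1ccccc1
F4 | step 6 | 4,6-dibromo-2-(4-bromo-2-hydroxyphenoxy)phenol | Oc1c(Br)cc(Br)cc1Oc1ccc(Br)cc1O
A1 | direct plan | 3,5-dibromo-2-methoxyphenol | COc1c(Br)cc(Br)cc1O
A2 | direct plan | 1-(3,5-dibromo-2-methoxyphenoxy)propan-2-one | COc1c(Br)cc(Br)cc1OCC(C)=O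
A3 | direct plan | sodium nitromalonaldehyde | [Na+].[O-]C=C(C=O)[N+](=O)[O-]
A4 | direct plan | 2-(3,5-dibromo-2-methoxyphenoxy)-4-nitrophenol | COc1c(Br)cc(Br)cc1Oc1cc([N+](=O)[O-])ccc1O
A5 | direct plan | 4-amino-2-(3,5-dibromo-2-methoxyphenoxy)phenyl methanesulfonate | COc1c(Br)cc(Br)cc1Oc1cc(N)ccc1OS(C)(=O)=O
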